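The percent of the Z charged is the unit of every reading below, and in that unit the E of this flask counts for 5 mol%. The north-west run is this same flask, followed so far.

- north-west: Z 5.0 × 10⁻⁴ M; Q 1.5 equiv; E 5 mol%; the very flask that is asked about, followed so far
- flask: Z 5.0 × 10⁻⁴ M; Q 1.50 equiv; E 5 mol%

- north-west (time / min: G / %, Z / %): 0.200: 7.9, 88.9; 0.333: 10.8, 83.8; 0.667: 19.3, 76.3; 1.33: 26.9, 68.4; 2.50: 36.2, 60.4

(standard deviation of a reading: 0.5 percentage points)

- the numbers in the tables scatter by 0.5 percentage points (one standard deviation)
- no earlier run changes the charge of E; that part of a forecast is a guess
- no earlier run changes the charge of Q; that part of a forecast is a guess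

- apparent order in Q when 10% of the Z are converted (percent change of the rate of making G for one percent more Q charged)
- apparent order in E when 10% of the Z are converted (percent change of the rate of making G for one percent more E charged)

The bench rule of thumb reads conversion of Z as yield of G and takes the rate as proportional to E. The balance of Z, the limiting reagent by charge, tests the first part: Z converted is G plus whatever sits on the catalyst. Loading over conversion gives 0.500 at 10%. This held share is the ceiling on the part of the converted Z missing from G, if each E holds one Z. The rule can therefore fail at the moment asked, since up to half of that Z need not be G yet.

The readings of the north-west run show the gap: Z + G falls short by 4.22% on average, which reads as 0.844 of the E held in a Z-derived resting state. If Q meets that form, the order in Q lies near one, though this is a guess because no run varies Q.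

In the north-west run the readings put the mean rate of making G over the first interval above that over the last by a factor 4.97, more than the factor 1.47 by which Z falls. Since that rate falls faster than Z, a larger charge of E is expected to reach the moment asked earlier, at a higher rate per E, so this reckoning puts the order in E above one, again untested by any run.

The forecast gave 0.6 for Q and 1 for E, holding that “the rate should be about first order in E, or slightly above if the catalyst dies”.

The flask gives 0.94 in Q and 1.4 in E, at a conversion reached after 0.155 min. The one-step fit, first order in Z and in E with all reacted Z read as G, returns 1.00 for E.

    Z + E → D (k = 2300 M⁻¹ s⁻¹)
    D → X (k = 27.0 s⁻¹)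
    Q + X → L (k = 290 M⁻¹ s⁻¹)
    L → E + G (k = 1.40 s⁻¹)
    Q ⇌ J (K = 5.70, k = 0.0290 s⁻¹)

At 6.00 min, with Z at 40.6% and G at 54.6%, the ceiling on the held share of this flask, loading over conversion, has dropped to 0.0842 of the Z converted, while X stands at 95.2% of the E charged.

The earlier runs and the new flask come from a simulation on assumed constants.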